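**Remark on numbering and configuration.** Guaiane numbering is used throughout: C1 ring-fusion CH, C2 CH2, C3 C=O, C4 =C–CH3, C5 ring-fusion sp2 carbon, C6 CH2, C7 CH bearing C11, C8 CH–O, C9 CH2, C10 CH–CH3, C11 CMe2–O. The SMILES is read as (1R,7S,8R,10S): H-1, CH3-10, O-8 and the C7 side chain all lie on one face of the seven-membered ring.

## The problem

The target is a guai-4-en-3-one: a cyclopentenone (C1–C5, ketone C3, tetrasubstituted C4=C5) fused through C1–C5 to a cycloheptane (C1, C10, C9, C8, C7, C6, C5). The seven-membered ring is slow to close end to end, and it must carry CH3 on C10, the propanoate on C8, CMe2OAc on C7 and H-1 all on the same face. The four stereocentres form two dyads, C1/C10 and C7/C8, insulated from each other by C9H2 on one side and by C6H2 and sp2 C5 on the other. Within a dyad control is easy: C10 steers C1 (adjacent, and C1 is the epimerisable γ-position of the enone), and C8 and C7 can be set together from a β-keto ester. Between the dyads the relay is weak, so each dyad needs its own source of absolute control. The sensitive groups are the tertiary acetate (elimination), the secondary propanoate (the two esters must be told apart, so they go on last, secondary first), the β-oxygenated C7/C8 unit (retro-aldol, dehydration) and the enone (1,2-addition, C1 epimerisation, oxa-Michael addition of O-8 to C5). The enabling feature is the oxidation pattern of the seven-membered ring: C5 and C8 are both at the carbonyl level and 1,4-related, and C7 carries a carboxyl-level carbon (C11). The ring is therefore a latent cyclohepta-1,5-diene bis(enol ether), C7(C11)=C8(O)–C9 joined to C6–C5(O)=C1–C10(CH3), that is, an enolised acetoacetate (three ring carbons) plus an enolised pent-3-en-2-one (four ring carbons).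

## Retrosynthesis

**Esters (16 ⇒ 15 ⇒ 14).** The two C–O acyl bonds are cut first, tertiary acetate then secondary propanoate, leading to diol 14. Any earlier placement would expose the esters to the base and organometallic steps. The forward reactions only need to distinguish a secondary from a tertiary alcohol.

**C11 methyls and C8–H (14 ⇒ 13 ⇒ 12).** The C11–CH3 bonds are cut to the methyl ester 13, and the C8–H bond to β-keto ester 12. Against the neighbouring cut C7–C11 (aldol with acetone), the ester is regiodefined and not prone to retro-aldol, and a β-keto ester allows C8 and C7 to be set in one reduction with dynamic kinetic resolution. The forward steps need a cis-selective, face-selective reduction and a double methyl addition that spares the enone.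

**Cyclopentenone (12 ⇒ 11 ⇒ 7 + 9).** The C4=C5 bond is cut by retro-aldol to 1,4-diketone 11, and C1–C2 by retro-Michael to the C5 silyl enol ether 7 and 2-nitrobut-1-ene 9 (from 2-nitrobutan-1-ol 8). Against a Pauson–Khand cut through C1–C5, this keeps the seven-membered ring intact and uses an enol ether whose regiochemistry (C5=C1) is fixed by the key step. The precursor 7 is monocyclic with one stereocentre. The forward reaction must attack C1 anti to CH3-10.

**Seven-membered ring (7 ⇒ 6 ⇒ 2 + 5, key step).** C6–C7 and C9–C10 are cut. This is a formal (4+3) disconnection into siloxydiene 2 (C6, C5, C1, C10) and siloxyvinyldiazoacetate 5 (C7, C8, C9, with C11 as the ester), passing through cis-divinylcyclopropane 6. Every ring carbon arrives at the right oxidation level and both partners are acyclic C5 building blocks. The forward reaction must cyclopropanate the enol ether end of 2 with high face selectivity and then undergo Cope rearrangement.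

**Partners (2 ⇒ 1; 5 ⇒ 4 ⇒ 3).** Diene 2 is the silyl enol ether of (E)-pent-3-en-2-one 1. Diazo compound 5 is the silyl enol ether of diazo ester 4, made by diazo transfer to methyl acetoacetate 3.

## Roads not taken

**Alternative 1:** intramolecular Pauson–Khand reaction, the most obvious cut for a bicyclic cyclopentenone (C1–C5, C2–C3 and C3–C4 formed at once from the acetonide-tethered 1,8-enyne A1 and CO). The closure of a seven-membered ring from a 1,8-enyne is the known weak point of this reaction, and the acetonide gives only partial preorganisation. A1 already needs all of C7, C8 and C10 set in a long linear sequence, so the precursor is hardly simpler than the product. The chosen plan builds the seven-membered ring by a sigmatropic shift from two C5 pieces and leaves the easy five-ring closure for later.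

**Alternative 2:** photochemical rearrangement of a cross-conjugated cyclohexadienone (C1–C5 formed, C5–C10 broken): eudesmadienone A2, irradiated in acetic acid, should give the 5/7 skeleton A3. The mechanism puts an acetoxy group on C10, where the target has hydrogen, and leaves H-1 on the wrong face. C10 would have to be deoxygenated and its configuration reset by an alkene hydrogenation of uncertain facial sense. A2 itself is a decalin with three stereocentres that no chiral-pool eudesmane supplies with oxygen at C8. The chosen plan delivers C10 directly as CH–CH3 with catalyst control.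

**Alternative 3:** intramolecular (4+3) cycloaddition of a 2-tethered furan with an oxyallyl cation (C1–C5 and C8–C9 formed) to the oxa-bridged tricycle A4, whose C5–O–C8 bridge would later be opened by E1cB elimination to reveal O-8 and C4=C5. The rigid bicycle is attractive for stereochemical relay. However, the oxyallyl unit leaves a ketone at C10 that must be turned into CH–CH3, and the C7 side chain must be added to the C6=C7 alkene with exo and regiocontrol. The tethered furan also needs several steps. The chosen (4+3) mapping puts every oxygen where the target needs it and avoids these corrections.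

Key step: step 4

## Route

**Step 1**
Reactants: 1 (E)-pent-3-en-2-one
Product: 2 (E)-2-(tert-butyldimethylsilyloxy)penta-1,3-diene
Conditions: TBSOTf, Et3N, Et2O, 0 °C
Reagents that add atoms: tert-butyldimethylsilyl trifluoromethanesulfonate (TBSOTf), CC(C)(C)[Si](C)(C)OS(=O)(=O)C(F)(F)F
Why: Soft enolisation of the methyl ketone at CH3 gives the cross-conjugated 2-siloxydiene; the (E)-propenyl geometry is untouched.

**Step 2**
Reactants: 3 methyl acetoacetate
Product: 4 methyl 2-diazo-3-oxobutanoate
Conditions: 4-acetamidobenzenesulfonyl azide, Et3N, MeCN, 0 °C to rt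
Reagents that add atoms: 4-acetamidobenzenesulfonyl azide (p-ABSA), CC(=O)Nc1ccc(cc1)S(=O)(=O)N=[N+]=[N-]
Why: Regitz diazo transfer to an active methylene compound.

**Step 3**
Reactants: 4 methyl 2-diazo-3-oxobutanoate
Product: 5 methyl 3-(tert-butyldimethylsilyloxy)-2-diazobut-3-enoate
Conditions: TBSOTf, Et3N, CH2Cl2, 0 °C
Reagents that add atoms: tert-butyldimethylsilyl trifluoromethanesulfonate (TBSOTf), CC(C)(C)[Si](C)(C)OS(=O)(=O)C(F)(F)F
Why: O-silylation of the acetyl group gives the siloxyvinyldiazoacetate, a standard vinylcarbenoid precursor.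

**Step 4**
Reactants: 2 (E)-2-(tert-butyldimethylsilyloxy)penta-1,3-diene; 5 methyl 3-(tert-butyldimethylsilyloxy)-2-diazobut-3-enoate
Product: 7 methyl (4S)-2,6-bis(tert-butyldimethylsilyloxy)-4-methylcyclohepta-1,5-diene-1-carboxylate, via cis-divinylcyclopropane 6 (not isolated)
Conditions: Rh2(R-PTAD)4 (1 mol %; PTAD = (1-adamantyl)(phthalimido)acetate), 2 in excess, hexanes, −26 °C, slow addition of 5; then 25–50 °C
Reagents that add atoms: none
Why: The dirhodium tetracarboxylate decomposes 5 with loss of N2 to a donor/acceptor vinylcarbenoid, which cyclopropanates the terminal, electron-rich CH2=C(OTBS) bond (C6=C5) of 2; the trans-disubstituted C1=C10 bond is not attacked by this class of carbenoid. The alkenyl group of the alkene ends up cis to the carbenoid vinyl group (away from the ester), giving cis-divinylcyclopropane 6, which undergoes Cope rearrangement through the obligatory boat transition state: C9–C10 forms and C5–C7 breaks. The closest known reaction type is the tandem cyclopropanation/Cope rearrangement (formal (4+3) cycloaddition) of this siloxyvinyldiazoacetate with acyclic dienes under chiral dirhodium carboxylate catalysis, and of vinylcarbenoids with 2-siloxydienes. The seven-membered ring is thus closed by a (2+1) carbenoid addition followed by a concerted [3,3]-sigmatropic shift, not by an end-to-end cyclisation. The only stereocentre of 7, C10, is set in the Cope step: the catalyst fixes 6 as (1R,2S), and the boat transition state with the methyl of the (E)-propenyl group exo transfers this to (S)-C10. Rh2(R-PTAD)4 is the enantiomer expected to give this sense. The step needs site selectivity (enol ether over propenyl, secured electronically and sterically), diastereoselectivity in the cyclopropanation, and a concerted rather than zwitterionic course, which the nonpolar solvent and low temperature favour.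

**Step 5**
Reactants: 8 2-nitrobutan-1-ol
Product: 9 2-nitrobut-1-ene
Conditions: phthalic anhydride, 150–180 °C, distillation under reduced pressure
Reagents that add atoms: none
Why: Standard dehydration of a β-nitro alcohol to the 2-nitroalkene, which serves as a 2-oxobutyl cation equivalent.

**Step 6**
Reactants: 7 methyl (4S)-2,6-bis(tert-butyldimethylsilyloxy)-4-methylcyclohepta-1,5-diene-1-carboxylate; 9 2-nitrobut-1-ene
Product: 11 methyl (4S,5R)-4-methyl-2,6-dioxo-5-(2-oxobutyl)cycloheptane-1-carboxylate, via silyl nitronate 10 (not isolated)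
Conditions: SnCl4, CH2Cl2, −78 °C; then 1 M HCl, THF, 25–50 °C
Reagents that add atoms: water, O
Why: Mukaiyama–Michael addition of the C5 silyl enol ether through C1 to the nitroalkene, followed by Nef hydrolysis of the nitronate to the C3 ketone; the β-siloxy enoate at C7=C8 is a vinylogous carbonate and far less nucleophilic, and is simply hydrolysed in the work-up. C2 enters anti to CH3-10, giving the 1,10-trans arrangement (H-1 cis to CH3-10).

**Step 7**
Reactants: 11 methyl (4S,5R)-4-methyl-2,6-dioxo-5-(2-oxobutyl)cycloheptane-1-carboxylate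
Product: 12 methyl (8S,8aR)-3,8-dimethyl-2,6-dioxo-1,2,4,5,6,7,8,8a-octahydroazulene-5-carboxylate
Conditions: KOtBu (2.2 equiv), t-BuOH/THF, 0 °C to rt; aq. NH4Cl
Reagents that add atoms: none
Why: Intramolecular aldol condensation of the 1,4-diketone (C4 onto C5) gives the tetrasubstituted cyclopentenone, while the β-keto ester is protected as its enolate. C1, now the γ-position of the enone, can equilibrate and is expected to settle trans to CH3-10.

**Step 8**
Reactants: 12 methyl (8S,8aR)-3,8-dimethyl-2,6-dioxo-1,2,4,5,6,7,8,8a-octahydroazulene-5-carboxylate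
Product: 13 methyl (5S,6R,8S,8aR)-6-hydroxy-3,8-dimethyl-2-oxo-1,2,4,5,6,7,8,8a-octahydroazulene-5-carboxylate
Conditions: RuCl[(R,R)-TsDPEN](p-cymene) (2 mol %), HCO2H/Et3N (5:2), CH2Cl2, 30 °C
Reagents that add atoms: none
Why: Asymmetric transfer hydrogenation with dynamic kinetic resolution: C7 epimerises through the enol and hydride adds anti to the C7 ester (Felkin–Anh), which gives the cis-hydroxy ester. The (R,R)-catalyst is expected to select the Si face of C8 (the face of axial attack in the conformer with equatorial CH3-10), and the hindered tetrasubstituted enone is not reduced.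

**Step 9**
Reactants: 13 methyl (5S,6R,8S,8aR)-6-hydroxy-3,8-dimethyl-2-oxo-1,2,4,5,6,7,8,8a-octahydroazulene-5-carboxylate
Product: 14 (5S,6R,8S,8aR)-6-hydroxy-5-(2-hydroxypropan-2-yl)-3,8-dimethyl-4,5,6,7,8,8a-hexahydroazulen-2(1H)-one
Conditions: LiHMDS (2.2 equiv), THF, −78 °C; then MeMgBr (5 equiv), −78 to 0 °C; aq. NH4Cl
Reagents that add atoms: methylmagnesium bromide, C[Mg]Br
Why: LiHMDS turns the C8 hydroxyl into its alkoxide and the enone into its cross-conjugated C2 enolate (in situ protection of the ketone), so the Grignard reagent adds twice to the ester only; the quench regenerates the enone, and C7 and C8 are untouched.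

**Step 10**
Reactants: 14 (5S,6R,8S,8aR)-6-hydroxy-5-(2-hydroxypropan-2-yl)-3,8-dimethyl-4,5,6,7,8,8a-hexahydroazulen-2(1H)-one
Product: 15 (5S,6R,8S,8aR)-5-(2-hydroxypropan-2-yl)-3,8-dimethyl-2-oxo-1,2,4,5,6,7,8,8a-octahydroazulen-6-yl propanoate
Conditions: (EtCO)2O (1.2 equiv), Et3N, DMAP (cat.), CH2Cl2, 0 °C
Reagents that add atoms: propanoic anhydride, CCC(=O)OC(=O)CC
Why: DMAP-catalysed acylation is much faster at the secondary C8 hydroxyl than at the tertiary C11 hydroxyl.

**Step 11**
Reactants: 15 (5S,6R,8S,8aR)-5-(2-hydroxypropan-2-yl)-3,8-dimethyl-2-oxo-1,2,4,5,6,7,8,8a-octahydroazulen-6-yl propanoate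
Product: 16 (5S,6R,8S,8aR)-5-(2-acetoxypropan-2-yl)-3,8-dimethyl-2-oxo-1,2,4,5,6,7,8,8a-octahydroazulen-6-yl propanoate
Conditions: Ac2O (excess), Et3N, DMAP (1 equiv), CH2Cl2, 40 °C
Reagents that add atoms: acetic anhydride, CC(=O)OC(C)=O
Why: Acetylation of a tertiary alcohol through the N-acetylpyridinium salt of DMAP under non-acidic conditions, which avoids ionisation and elimination at C11.

## Compound list

1 | (E)-pent-3-en-2-one | C/C=C/C(C)=O | starting material
2 | (E)-2-(tert-butyldimethylsilyloxy)penta-1,3-diene | C=C(O[Si](C)(C)C(C)(C)C)/C=C/C | intermediate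
3 | methyl acetoacetate (methyl 3-oxobutanoate) | COC(=O)CC(C)=O | starting material
4 | methyl 2-diazo-3-oxobutanoate | COC(=O)C(=[N+]=[N-])C(C)=O | intermediate
5 | methyl 3-(tert-butyldimethylsilyloxy)-2-diazobut-3-enoate | COC(=O)C(=[N+]=[N-])C(=C)O[Si](C)(C)C(C)(C)C | intermediate
6 | methyl (1R,2S)-2-(tert-butyldimethylsilyloxy)-1-[1-(tert-butyldimethylsilyloxy)ethenyl]-2-[(E)-prop-1-enyl]cyclopropane-1-carboxylate (the two alkenyl groups cis) | COC(=O)[C@@]1(C(=C)O[Si](C)(C)C(C)(C)C)C[C@]1(O[Si](C)(C)C(C)(C)C)/C=C/C | intermediate
7 | methyl (4S)-2,6-bis(tert-butyldimethylsilyloxy)-4-methylcyclohepta-1,5-diene-1-carboxylate | COC(=O)C1=C(O[Si](C)(C)C(C)(C)C)C[C@H](C)C=C(O[Si](C)(C)C(C)(C)C)C1 | intermediate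
8 | 2-nitrobutan-1-ol (racemic) | CCC(CO)[N+](=O)[O-] | starting material
9 | 2-nitrobut-1-ene | CCC(=C)[N+](=O)[O-] | intermediate
10 | methyl (4S,5R)-2-(tert-butyldimethylsilyloxy)-5-{2-[(tert-butyldimethylsilyloxy)(oxido)azaniumylidene]butyl}-4-methyl-6-oxocyclohept-1-ene-1-carboxylate (silyl nitronate) | COC(=O)C1=C(O[Si](C)(C)C(C)(C)C)C[C@H](C)[C@@H](CC(CC)=[N+]([O-])O[Si](C)(C)C(C)(C)C)C(=O)C1 | intermediate
11 | methyl (4S,5R)-4-methyl-2,6-dioxo-5-(2-oxobutyl)cycloheptane-1-carboxylate (C1 epimers and enol form) | O=C1C[C@H](C)[C@@H](CC(=O)CC)C(=O)CC1C(=O)OC | intermediate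
12 | methyl (8S,8aR)-3,8-dimethyl-2,6-dioxo-1,2,4,5,6,7,8,8a-octahydroazulene-5-carboxylate (C5 epimers and enol form) | O=C1C[C@H](C)[C@H]2CC(=O)C(C)=C2CC1C(=O)OC | intermediate
13 | methyl (5S,6R,8S,8aR)-6-hydroxy-3,8-dimethyl-2-oxo-1,2,4,5,6,7,8,8a-octahydroazulene-5-carboxylate | O[C@@H]1C[C@H](C)[C@H]2CC(=O)C(C)=C2C[C@@H]1C(=O)OC | intermediate
14 | (5S,6R,8S,8aR)-6-hydroxy-5-(2-hydroxypropan-2-yl)-3,8-dimethyl-4,5,6,7,8,8a-hexahydroazulen-2(1H)-one | O[C@@H]1C[C@H](C)[C@H]2CC(=O)C(C)=C2C[C@@H]1C(C)(C)O | intermediate
15 | (5S,6R,8S,8aR)-5-(2-hydroxypropan-2-yl)-3,8-dimethyl-2-oxo-1,2,4,5,6,7,8,8a-octahydroazulen-6-yl propanoate | CCC(=O)O[C@@H]1C[C@H](C)[C@H]2CC(=O)C(C)=C2C[C@@H]1C(C)(C)O | intermediate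
16 | (5S,6R,8S,8aR)-5-(2-acetoxypropan-2-yl)-3,8-dimethyl-2-oxo-1,2,4,5,6,7,8,8a-octahydroazulen-6-yl propanoate (CNP0288556.1) | CCC(=O)O[C@@H]1C[C@H](C)[C@H]2CC(=O)C(C)=C2C[C@@H]1C(C)(C)OC(C)=O | target

## Step count and least certain steps

Total: 11 steps. Longest linear sequence: 9 steps (3 → 4 → 5 → 7 → 11 → 12 → 13 → 14 → 15 → 16; steps 2, 3, 4, 6, 7, 8, 9, 10, 11).

**Step 4 (key step).** The most likely failure is loss of stereochemical fidelity at C10. The electron-rich enol ether may react in a stepwise, zwitterionic manner, or give the trans-divinylcyclopropane, which reaches the Cope geometry only by ring opening and reclosure; either erodes the enantiocontrol. The sense of induction of the chosen catalyst enantiomer also has to be confirmed. Competing (3+2) annulation and carbenoid dimerisation would lower the efficiency.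
Fallback, from 5, returning at 7: the same carbenoid chemistry is run without any stereochemical demand on commercial 2-(trimethylsilyloxy)buta-1,3-diene (Rh2(OPiv)4, hexanes) to give achiral methyl 2-(tert-butyldimethylsilyloxy)-6-(trimethylsilyloxy)cyclohepta-1,5-diene-1-carboxylate F1. Saegusa oxidation (Pd(OAc)2, MeCN) converts its C5 enol ether into methyl 2-(tert-butyldimethylsilyloxy)-6-oxocyclohepta-1,4-diene-1-carboxylate F2. Copper-catalysed asymmetric conjugate addition of AlMe3 to C10 (Cu(OTf)2, a BINOL-derived phosphoramidite ligand of the enantiomer that gives (S)-C10, Et2O, −30 °C), with trapping of the enolate by TBSOTf, then gives 7. C10 is thus set by a conjugate addition instead of by the cycloaddition.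

**Step 8.** The most likely failure is poor facial selectivity of hydride transfer at C8 relative to the remote C10 centre (catalyst and ring bias mismatched, or the ester not directing as assumed), or C7 epimerisation too slow for an efficient dynamic resolution.
Fallback, from 12, returning at 14: chelation-controlled hydrogenation (H2, RuCl2[(S)-BINAP], CH2Cl2) has a predictable sense at C8 and gives the trans-hydroxy ester methyl (5S,6S,8S,8aR)-6-hydroxy-3,8-dimethyl-2-oxo-1,2,4,5,6,7,8,8a-octahydroazulene-5-carboxylate F3, with C7 already correct. Mitsunobu inversion at C8 (PhCO2H, PPh3, DIAD) gives methyl (5S,6R,8S,8aR)-6-(benzoyloxy)-3,8-dimethyl-2-oxo-1,2,4,5,6,7,8,8a-octahydroazulene-5-carboxylate F4. F4 is taken through the conditions of step 9; the excess MeMgBr also cleaves the benzoate and gives 14.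

**Step 9.** The most likely failure is incomplete masking of the enone, leading to 1,2-addition of the Grignard reagent at C3. Retro-aldol opening of the β-alkoxide ester, and reversible oxa-Michael addition of the C8 alkoxide to C5 that persists after the quench, are further possibilities.
Fallback, from 13, returning at 14: Luche reduction (NaBH4, CeCl3·7H2O, MeOH, −78 °C) turns the enone into the allylic alcohol methyl (5S,6R,8S,8aR)-2,6-dihydroxy-3,8-dimethyl-1,2,4,5,6,7,8,8a-octahydroazulene-5-carboxylate F5. Excess MeMgBr gives (5S,6R,8S,8aR)-5-(2-hydroxypropan-2-yl)-3,8-dimethyl-1,2,4,5,6,7,8,8a-octahydroazulene-2,6-diol F6. MnO2 (CH2Cl2) re-oxidises only the allylic C3 hydroxyl and gives 14.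

**Step 6.** The most likely failure is Lewis-acid-induced polymerisation of the nitroalkene or protodesilylation of the C5 enol ether before C–C bond formation, which would lose the regiochemistry. Incomplete Nef hydrolysis is a lesser concern.
Fallback, from 7, returning at 11: phenylthioalkylation of the silyl enol ether with 1-chloro-1-(phenylsulfanyl)butan-2-one (ZnBr2 or TiCl4, CH2Cl2, −78 °C, acidic work-up) gives methyl (4S,5R)-4-methyl-2,6-dioxo-5-[2-oxo-1-(phenylsulfanyl)butyl]cycloheptane-1-carboxylate F7. Reductive removal of sulfur (Zn, AcOH) gives 11.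

## Further compounds

F1 | step 4 | methyl 2-(tert-butyldimethylsilyloxy)-6-(trimethylsilyloxy)cyclohepta-1,5-diene-1-carboxylate | COC(=O)C1=C(O[Si](C)(C)C(C)(C)C)CCC=C(O[Si](C)(C)C)C1
F2 | step 4 | methyl 2-(tert-butyldimethylsilyloxy)-6-oxocyclohepta-1,4-diene-1-carboxylate | COC(=O)C1=C(O[Si](C)(C)C(C)(C)C)CC=CC(=O)C1
F3 | step 8 | methyl (5S,6S,8S,8aR)-6-hydroxy-3,8-dimethyl-2-oxo-1,2,4,5,6,7,8,8a-octahydroazulene-5-carboxylate | O[C@H]1C[C@H](C)[C@H]2CC(=O)C(C)=C2C[C@@H]1C(=O)OC
F4 | step 8 | methyl (5S,6R,8S,8aR)-6-(benzoyloxy)-3,8-dimethyl-2-oxo-1,2,4,5,6,7,8,8a-octahydroazulene-5-carboxylate | O=C(O[C@@H]1C[C@H](C)[C@H]2CC(=O)C(C)=C2C[C@@H]1C(=O)OC)c1ccccc1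
F5 | step 9 | methyl (5S,6R,8S,8aR)-2,6-dihydroxy-3,8-dimethyl-1,2,4,5,6,7,8,8a-octahydroazulene-5-carboxylate (C2 epimers) | O[C@@H]1C[C@H](C)[C@H]2CC(O)C(C)=C2C[C@@H]1C(=O)OC
F6 | step 9 | (5S,6R,8S,8aR)-5-(2-hydroxypropan-2-yl)-3,8-dimethyl-1,2,4,5,6,7,8,8a-octahydroazulene-2,6-diol (C2 epimers) | O[C@@H]1C[C@H](C)[C@H]2CC(O)C(C)=C2C[C@@H]1C(C)(C)O
F7 | step 6 | methyl (4S,5R)-4-methyl-2,6-dioxo-5-[2-oxo-1-(phenylsulfanyl)butyl]cycloheptane-1-carboxylate (epimers at ring C1 and at the sulfur-bearing carbon) | O=C1C[C@H](C)[C@@H](C(Sc2ccccc2)C(=O)CC)C(=O)CC1C(=O)OC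
A1 | alternative 1 | (5S,6R)-5-(but-2-yn-1-yl)-2,2,4,4-tetramethyl-6-[(2S)-2-methylbut-3-en-1-yl]-1,3-dioxane | C=C[C@@H](C)C[C@H]1OC(C)(C)OC(C)(C)[C@H]1CC#CC
A2 | alternative 2 | 8β,11-dihydroxy-7αH-eudesma-1,4-dien-3-one (10β-methyl) | CC1=C2C[C@H](C(C)(C)O)[C@H](O)C[C@@]2(C)C=CC1=O
A3 | alternative 2 | 10α-acetoxy-8β,11-dihydroxy-1αH,7αH-guai-4-en-3-one | CC(=O)O[C@]1(C)C[C@@H](O)[C@@H](C(C)(C)O)CC2=C(C)C(=O)C[C@H]21
A4 | alternative 3 | oxa-bridged (4+3) adduct: 8-oxabicyclo[3.2.1]oct-6-en-3-one (C10 ketone, C5–O–C8 bridge, C6=C7 alkene) fused at C5–C1 to 2-methylcyclopentanone ethylene ketal, H-1 on the side of the oxygen bridge, C4 epimers | O=C1C[C@@H]2C=C[C@]3(O2)C(C)C4(OCCO4)C[C@H]13
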